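A neighbour of this flask differs in one charge, its free base, and what you can carry from one to the other is a single acid level.

electrophile 0.33 M; free base 0.800 equiv; solid nucleophile 2.00 equiv; time 10 min

- part of the electrophile that has reacted at 10 min
- share of free nucleophile in free nucleophile and protonated nucleophile together, at 10 min

    solid nucleophile ⇌ nucleophile, rate k1*(cs1 - [nucleophile]) while solid is left; crystals form when [nucleophile] > cs1 (cs1 = 0.14 M, k1 = 0.012 s⁻¹)
    acid set free + free base ⇌ salt of the base (K2 = 39000 M⁻¹, k2 = 0.58 M⁻¹ s⁻¹)
    electrophile + nucleophile → acid set free + product (k3 = 0.18 M⁻¹ s⁻¹)
    nucleophile + acid set free ⇌ protonated nucleophile, settled at all times (K4 = 560 M⁻¹)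
    2 nucleophile → homo dimer (k5 = 0.37 M⁻¹ s⁻¹)

- where a step has two of a species, its rate is k times that concentration squared, and two are used at each turn
- solid nucleophile is a solid; its amount is given per volume of the solution
- at the start none of the solid nucleophile is in solution
- run time (flask): 10 min

Protonation of the nucleophile is kept at balance, so protonated over free nucleophile equals 560 M⁻¹ times the acid set free. Call the even-split level, the acid concentration at which free and protonated nucleophile stand equal, 0.00179 M. The free share is then one over one plus the acid divided by that level.

To use this you need the acid at 10 min, so reckon by hand. The solid dissolves at most at 0.101 M min⁻¹, its coefficient times its solubility, so the 0.660 M charged needs at least 6.55 min, less than the run. While solid lasts, let coupling with the electrophile as charged and dimerisation, two nucleophile per turn, take what the feed brings. Setting these equal gives nucleophile 0.0222 M. Held there, the electrophile decays pseudo-first-order with time constant 4.18 min, which integrates to 90.9% reacted.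

Next, suppose free base takes acid as fast as coupling makes it, with electrophile over base as charged (0.264 M of base). That gives acid 0.00860 M, and the rule turns this into a free share of 17.2%.

The weak link is that balance. Acid made is shared with protonated nucleophile, which acts as a buffer, and the time constant of that buffer, one plus 560 M⁻¹ times nucleophile, over 0.58 M⁻¹ s⁻¹ times base, is 1.46 min with base as charged. With base down by a factor 4 it is 5.84 min, still shorter than the run. So the acid lags by minutes, and I keep both figures.

The forecast says 91% and 27%, holding that “Base capture of the acid is slow”. On conversion it stands with my figure, and on the share it stands higher.

The flask gives 92.1% and 15.9%.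

At 10.0 min this flask holds acid set free 0.00945 M, which is 5.28 times the even-split level, and the rule returns a free share of 15.9%. That is where the flask parts from the forecast, its simulated share lying 11 percentage points lower. The neighbour charged with 2.00 equiv of free base holds, at 10.0 min, acid set free 8.01 × 10⁻⁴ M, less than that level. Put into the rule, that acid level is a free share of 69.0% in the neighbour, which has 94.0% of its electrophile reacted.

Its constants were set for the occasion; the flask was simulated.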